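Assumption: the SMILES is taken as drawn, i.e. (S) at C-2 of the dihydrobenzofuran and (S) at the α-carbon of the 2-methylbutanoyl group.

**Retrosynthetic overview**
1. Last bond: the CH2 bridge. The free aromatic carbon (C-5) of the dihydrobenzofuran adds to a 3-methylene-pyran-2,4-dione made in the flask from the pyrone and a CH2=NMe2+ salt.
2. Dihydrofuran ring: direct oxidative cyclisation (loss of 2 H) of an ortho-prenyl phenol with Pd(OCOCF3)2 and a chiral bis(oxazoline) ligand. This closes the ring and sets C-2 in one step, as in the oxidative cyclisation of prenyl phenols in nature. The para-OH is silylated so that only the OH next to the ketone can close.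
3. Prenyl acylphloroglucinol: aromatic C-prenylation of (S)-2-methylbutanoylphloroglucinol, made from phloroglucinol and (S)-2-methylbutanoic acid (source of the side-chain stereocentre).
4. Pyrone ring: lactonisation of the linear triketide ester (propionyl + methylmalonyl + malonyl pattern) from the dianion of methyl 3-oxopentanoate and a propionyl donor.
5. Ring order: benzene ring bought; pyrone ring made separately; dihydrofuran ring closed before the two halves are joined.

**Route**

Step 1
Reactants: 1 (2S)-2-methylbutanoic acid; 2 phloroglucinol (benzene-1,3,5-triol)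
Product: 4 (2S)-2-methyl-1-(2,4,6-trihydroxyphenyl)butan-1-one, via (2S)-2-methylbutanoyl chloride 3 (not isolated)
Conditions: (COCl)2 (1.0 equiv), DMF (cat.), CH2Cl2, 0 °C → rt; solution added to 2 and AlCl3 (3.5 equiv), PhNO2/CH2Cl2, 0 °C → rt; ice/1 M HCl
Reagents that add atoms: oxalyl chloride, ClC(=O)C(=O)Cl (gives the chlorine of 3 only; none of its atoms stays in 4)
Why: Friedel–Crafts acylation of the symmetrical, electron-rich triol by the acid chloride formed in the flask, the first acyl group deactivating the ring against a second; no new stereocentre is made, the (S) centre comes unchanged from 1, and working at or below room temperature keeps enolisation of the aluminium-bound ketone (the only racemisation path) slow (ee of 4 checked by chiral HPLC).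

Step 2
Reactants: 4 (2S)-2-methyl-1-(2,4,6-trihydroxyphenyl)butan-1-one; 5 prenyl bromide (1-bromo-3-methylbut-2-ene)
Product: 6 (2S)-2-methyl-1-[2,4,6-trihydroxy-3-(3-methylbut-2-en-1-yl)phenyl]butan-1-one
Conditions: 5 (0.9 equiv), 10% aq. KOH, 0 °C, 1 h; then 1 M HCl (unreacted 4 recovered)
Reagents that add atoms: none
Why: Aromatic C-prenylation (C-alkylation of the ambident phloroglucinol phenolate in water, SN2 on the allylic bromide), where the protic medium shields oxygen, C-3 and C-5 are equivalent so only one mono-prenyl product can form, a deficit of bromide limits diprenylation, and the side-chain stereocentre is untouched because the ketone of the polyanion is a very poor carbon acid.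

Step 3
Reactants: 6 (2S)-2-methyl-1-[2,4,6-trihydroxy-3-(3-methylbut-2-en-1-yl)phenyl]butan-1-one
Product: 7 (2S)-1-{2,6-dihydroxy-3-(3-methylbut-2-en-1-yl)-4-[tri(propan-2-yl)silyloxy]phenyl}-2-methylbutan-1-one
Conditions: TIPSCl (1.05 equiv), imidazole (2.2 equiv), DMF, 0 °C
Reagents that add atoms: triisopropylsilyl chloride (TIPSCl), CC(C)[Si](Cl)(C(C)C)C(C)C
Why: Selective O-silylation, because the OH para to the ketone is the most acidic and the only one that can never be hydrogen-bonded to the carbonyl, so it reacts first with one equivalent of the bulky silyl chloride while the two ketone-flanked OH groups stay free; this blocks the para oxygen so that only the ortho OH can close the furan ring in the next step.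

Step 4
Reactants: 7 (2S)-1-{2,6-dihydroxy-3-(3-methylbut-2-en-1-yl)-4-[tri(propan-2-yl)silyloxy]phenyl}-2-methylbutan-1-one
Product: 8 (2S)-1-{(2S)-6-hydroxy-2-(prop-1-en-2-yl)-4-[tri(propan-2-yl)silyloxy]-2,3-dihydro-1-benzofuran-7-yl}-2-methylbutan-1-one
Conditions: Pd(OCOCF3)2 (10 mol%), (S,S)-iPr-boxax [(S)-2,2'-bis((4S)-4-isopropyl-4,5-dihydrooxazol-2-yl)-1,1'-binaphthyl] (20 mol%), p-benzoquinone (2 equiv), MeOH, 40 → 60 °C
Reagents that add atoms: none
Why: Proposed new method: an enantioselective Wacker-type oxidative cyclisation of a prenyl group on an acylphloroglucinol is not known, but the cationic divalent palladium–bis(oxazoline) complex should bind the one OH that can reach the alkene (the para oxygen is silylated, the 6-OH is chelated to the ketone and has no prenyl neighbour), add oxygen and palladium syn across the double bond in the 5-exo mode (palladium on the tertiary carbon, as in the known tetrasubstituted cases), and lose a β-hydrogen from a methyl group to release the isopropenyl group while benzoquinone reoxidises zerovalent palladium; the ligand selects the alkene face and thus sets C-2 under catalyst control, (S) being expected from the sense seen with 2-(2,3-dimethylbut-2-enyl)phenol (the mirror-image ligand is used if the sense proves opposite); closest known reactions are the Pd(OCOCF3)2/boxax asymmetric Wacker-type cyclisation of ortho-allyl phenols and the Pd(OAc)2 cyclisation of 2-prenylphenol to 2-isopropenyl-2,3-dihydrobenzofuran.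

Step 5
Reactants: 8 (2S)-1-{(2S)-6-hydroxy-2-(prop-1-en-2-yl)-4-[tri(propan-2-yl)silyloxy]-2,3-dihydro-1-benzofuran-7-yl}-2-methylbutan-1-one
Product: 9 (2S)-1-[(2S)-4,6-dihydroxy-2-(prop-1-en-2-yl)-2,3-dihydro-1-benzofuran-7-yl]-2-methylbutan-1-one
Conditions: Bu4NF (1.1 equiv), AcOH (1.1 equiv), THF, 0 °C
Reagents that add atoms: none
Why: Fluoride-driven cleavage of an aryl silyl ether (Si–F bond formation, ketone-stabilised phenolate as leaving group), buffered with AcOH so that the allylic aryl ether and both stereocentres see neither strong base nor acid.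

Step 6
Reactants: 10 methyl 3-oxopentanoate; 11 N-methoxy-N-methylpropanamide
Product: 13 6-ethyl-4-hydroxy-5-methyl-2H-pyran-2-one, via methyl 4-methyl-3,5-dioxoheptanoate 12 (not isolated)
Conditions: NaH (1.1 equiv), THF, 0 °C; n-BuLi (1.05 equiv), 0 °C; 11 (1.0 equiv), −78 → 0 °C; AcOH (2.2 equiv); solvent swapped to PhMe in the same flask, DBU (1.5 equiv), 90 °C; 1 M HCl
Reagents that add atoms: none
Why: Claisen-type γ-acylation of the β-keto ester dianion with a Weinreb amide (the stable tetrahedral adduct prevents over-addition) gives the linear triketide ester 12, whose C-5 enol oxygen then attacks the ester under DBU (6-exo-trig lactonisation, the chemical counterpart of triketide release as a pyrone) to give the 4-hydroxy-2-pyrone; no stereocentre survives.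

Step 7
Reactants: 13 6-ethyl-4-hydroxy-5-methyl-2H-pyran-2-one; 14 Eschenmoser's salt (N,N-dimethylmethyleneiminium iodide); 9 (2S)-1-[(2S)-4,6-dihydroxy-2-(prop-1-en-2-yl)-2,3-dihydro-1-benzofuran-7-yl]-2-methylbutan-1-one
Product: 17 CNP0261501.1, 3-({(2S)-4,6-dihydroxy-7-[(2S)-2-methylbutanoyl]-2-(prop-1-en-2-yl)-2,3-dihydro-1-benzofuran-5-yl}methyl)-6-ethyl-4-hydroxy-5-methyl-2H-pyran-2-one, via pyrone Mannich base hydroiodide 15 (not isolated), via 3-methylidenepyrandione 16 (not isolated)
Conditions: 13, 14 (1.05 equiv), MeCN, rt, 1 h; then 9 (1.0 equiv), 60 °C, 4 h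
Reagents that add atoms: none
Why: Mannich reaction at pyrone C-3, thermal E1cB loss of dimethylamine to the methylene-dione 16 (an ortho-quinone-methide-like Michael acceptor) and conjugate addition of the only free aromatic carbon of 9 (C-5, between two OH groups) with rearomatisation build the methylene bridge under nearly neutral conditions that leave the isopropenyl group, the allylic aryl ether and both stereocentres untouched.

**Compound list**
1 | (2S)-2-methylbutanoic acid | CC[C@H](C)C(=O)O | starting material
2 | phloroglucinol (benzene-1,3,5-triol) | Oc1cc(O)cc(O)c1 | starting material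
3 | (2S)-2-methylbutanoyl chloride | CC[C@H](C)C(=O)Cl | intermediate (not isolated)
4 | (2S)-2-methyl-1-(2,4,6-trihydroxyphenyl)butan-1-one | CC[C@H](C)C(=O)c1c(O)cc(O)cc1O | intermediate
5 | prenyl bromide (1-bromo-3-methylbut-2-ene) | CC(C)=CCBr | starting material
6 | (2S)-2-methyl-1-[2,4,6-trihydroxy-3-(3-methylbut-2-en-1-yl)phenyl]butan-1-one | CC[C@H](C)C(=O)c1c(O)cc(O)c(CC=C(C)C)c1O | intermediate
7 | (2S)-1-{2,6-dihydroxy-3-(3-methylbut-2-en-1-yl)-4-[tri(propan-2-yl)silyloxy]phenyl}-2-methylbutan-1-one | CC[C@H](C)C(=O)c1c(O)cc(O[Si](C(C)C)(C(C)C)C(C)C)c(CC=C(C)C)c1O | intermediate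
8 | (2S)-1-{(2S)-6-hydroxy-2-(prop-1-en-2-yl)-4-[tri(propan-2-yl)silyloxy]-2,3-dihydro-1-benzofuran-7-yl}-2-methylbutan-1-one | C=C(C)[C@@H]1Cc2c(O[Si](C(C)C)(C(C)C)C(C)C)cc(O)c(C(=O)[C@@H](C)CC)c2O1 | intermediate
9 | (2S)-1-[(2S)-4,6-dihydroxy-2-(prop-1-en-2-yl)-2,3-dihydro-1-benzofuran-7-yl]-2-methylbutan-1-one | C=C(C)[C@@H]1Cc2c(O)cc(O)c(C(=O)[C@@H](C)CC)c2O1 | intermediate
10 | methyl 3-oxopentanoate | CCC(=O)CC(=O)OC | starting material
11 | N-methoxy-N-methylpropanamide | CCC(=O)N(C)OC | starting material
12 | methyl 4-methyl-3,5-dioxoheptanoate (C-4 not configurationally stable, no stereodescriptor) | CCC(=O)C(C)C(=O)CC(=O)OC | intermediate (not isolated)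
13 | 6-ethyl-4-hydroxy-5-methyl-2H-pyran-2-one | CCc1oc(=O)cc(O)c1C | intermediate
14 | Eschenmoser's salt (N,N-dimethylmethyleneiminium iodide) | C=[N+](C)C.[I-] | starting material
15 | 3-[(dimethylamino)methyl]-6-ethyl-4-hydroxy-5-methyl-2H-pyran-2-one hydroiodide | CCc1oc(=O)c(C[NH+](C)C)c(O)c1C.[I-] | intermediate (not isolated)
16 | 6-ethyl-5-methyl-3-methylidene-2H-pyran-2,4(3H)-dione | CCC1=C(C)C(=O)C(=C)C(=O)O1 | intermediate (not isolated)
17 | CNP0261501.1, 3-({(2S)-4,6-dihydroxy-7-[(2S)-2-methylbutanoyl]-2-(prop-1-en-2-yl)-2,3-dihydro-1-benzofuran-5-yl}methyl)-6-ethyl-4-hydroxy-5-methyl-2H-pyran-2-one | C=C(C)[C@@H]1Cc2c(O)c(Cc3c(O)c(C)c(CC)oc3=O)c(O)c(C(=O)[C@@H](C)CC)c2O1 | target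

**Step count and risks**

Total steps: 7 (steps 1–5 and 7 in the main line, step 6 for the pyrone). Longest linear sequence: 6 steps (1 → 2 → 3 → 4 → 5 → 7).

Most likely to fail, first: step 4. The prenyl case has no asymmetric precedent, so the ee at C-2 (seen as the diastereomer ratio against the fixed side-chain centre) may be low. 6-endo closure to a 2,2-dimethylchromene may compete, and the keto-phenol may tie up palladium. The fallback sets out from 7 and goes through the epoxide instead of direct C–H loss. Epoxidation of the prenyl double bond uses the D-fructose-derived ketone 1,2:4,5-di-O-isopropylidene-β-D-erythro-2,3-hexodiulo-2,6-pyranose (30 mol%) and KHSO5 (as 2KHSO5·KHSO4·K2SO4) in MeCN/dimethoxymethane with aqueous K2CO3 buffer at 0 °C. By analogy with trans-disubstituted and trisubstituted alkenes this gives the (2R) epoxide F1. The free ortho OH opens it 5-exo with inversion (in the buffer, or with K2CO3 in MeOH) to the (2S) tertiary alcohol F2. Dehydration towards a methyl group with the Burgess reagent (methyl N-(triethylammoniosulfonyl)carbamate, PhMe, 50 °C) then comes back to the route at 8.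

Second: step 3. The prenyl group next to the para OH may slow silylation enough for the 6-O-silyl or a bis-silyl ether to form. The fallback sets out from 4 and reverses the order, so that the selectivity is decided on the symmetrical compound. Compound 4 is silylated (TIPSCl, imidazole, DMF, 0 °C) to the para silyl ether F3, in which C-3 and C-5 are still equivalent. C-prenylation with 5 and DBU in THF (non-aqueous, so the silyl ether survives) then comes back to the route at 7.

Third: step 1. The α-stereocentre may erode under AlCl3/HCl. The fallback sets out from 1 and avoids the strong Lewis acid in the C–C bond-forming step. Acid 1 is converted with (CF3CO)2O and a trace of H3PO4 into its mixed anhydride, which acylates commercial 1,3,5-trimethoxybenzene at room temperature to give the trimethoxyphenyl ketone F4. Threefold demethylation with BBr3 (CH2Cl2, −78 °C → rt) then comes back to the route at 4.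

**Further compounds**
F1 | step 4 | (2S)-1-{3-{[(2R)-3,3-dimethyloxiran-2-yl]methyl}-2,6-dihydroxy-4-[tri(propan-2-yl)silyloxy]phenyl}-2-methylbutan-1-one | CC[C@H](C)C(=O)c1c(O)cc(O[Si](C(C)C)(C(C)C)C(C)C)c(C[C@H]2OC2(C)C)c1O
F2 | step 4 | (2S)-1-{(2S)-6-hydroxy-2-(2-hydroxypropan-2-yl)-4-[tri(propan-2-yl)silyloxy]-2,3-dihydro-1-benzofuran-7-yl}-2-methylbutan-1-one | CC(C)(O)[C@@H]1Cc2c(O[Si](C(C)C)(C(C)C)C(C)C)cc(O)c(C(=O)[C@@H](C)CC)c2O1
F3 | step 3 | (2S)-1-{2,6-dihydroxy-4-[tri(propan-2-yl)silyloxy]phenyl}-2-methylbutan-1-one | CC[C@H](C)C(=O)c1c(O)cc(O[Si](C(C)C)(C(C)C)C(C)C)cc1O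
F4 | step 1 | (2S)-2-methyl-1-(2,4,6-trimethoxyphenyl)butan-1-one | CC[C@H](C)C(=O)c1c(OC)cc(OC)cc1OC
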